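The numbers in the tables are simulated from invented constants, and the scatter is random.

**The gap.** By 120 min Thursday's flask had made 21% of target while 23.0% of the charge had gone elsewhere, a split not far from even, so you ask where that even split lies in the flasks below.

| flask | starting material | protic impurity | free enzyme | temperature | remark | time |
|---|---|---|---|---|---|---|
| Friday's | 0.069 M | 0.069 M | 3.5 µM | −2 °C | run made earlier |  |
| Thursday's | 0.069 M | 0.069 M | 5.2 µM | 14 °C | run made earlier |  |
| Wednesday's | 0.069 M | 0.14 M | 6.9 µM | −2 °C | run made earlier |  |
| violet | 0.069 M | 0.0690 M | 6.9 µM |  | at −10 °C until 2.5 h, from then on at 20 °C | 8.0 h |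
| blue | 0.069 M | 0.0690 M | 6.9 µM | −10 °C |  | 8.0 h |
| grey | 0.069 M | 0.0690 M | 6.9 µM | 20 °C |  | 8.0 h |

Friday's run (percent of the starting material charged)

| time / h | target / % | starting material / % |
|---|---|---|
| 0.417 | 1 | 97 |
| 1.33 | 9 | 90 |
| 2.50 | 15 | 84 |
| 4.00 | 24 | 71 |
| 5.00 | 28 | 62 |
| 6.00 | 32 | 54 |

Thursday's run (percent of the starting material charged)

| time / min | target / % | starting material / % |
|---|---|---|
| 20.0 | 2 | 94 |
| 40.0 | 7 | 82 |
| 60.0 | 11 | 73 |
| 80.0 | 14 | 70 |
| 90.0 | 15 | 64 |
| 120 | 21 | 56 |

Wednesday's run (percent of the starting material charged)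

| time / h | target / % | starting material / % |
|---|---|---|
| 0.500 | 6 | 91 |
| 1.50 | 19 | 78 |
| 3.00 | 31 | 59 |
| 5.00 | 50 | 36 |
| 6.00 | 60 | 26 |

(scatter of a reading: 1.5 percentage points)

1. the best flask by amount of target, in percent of the starting material charged; "all alike" if 1.5 percentage points covers them all (violet / blue / grey / all alike)
2. amount of target at the end, in percent of the starting material charged, violet
3. amount of target at the end, in percent of the starting material charged, blue
4. amount of target at the end, in percent of the starting material charged, grey



**Two rates.** Target climbs about linearly and with the enzyme: scaled to 6.9 µM of free enzyme, Friday's run gives 0.105 h⁻¹ of the charge, beside Wednesday's 0.100 h⁻¹ at twice the impurity, and Thursday's gives 0.139 h⁻¹. You treat the gap as first order in starting material, using the mean amount, which gives 0.0303 h⁻¹ at −2 °C and 0.147 h⁻¹ at 14 °C. A straight line of logarithm against temperature then carries both rates outward: at 20 °C target runs at 0.155 h⁻¹ and the loss constant is 0.267 h⁻¹, and at −10 °C they are 0.0913 h⁻¹ and 0.0137 h⁻¹.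

**The level.** Their quotient at 20 °C is 58.0%; call it the even-split level, the amount of starting material, as a share of the charge, at which loss and target run equally fast. With target running at a constant rate and the loss first order at one temperature, while starting material falls from a to b, target gains level × ln((a + level)/(b + level)).

**Weak link.** Taken down to an empty flask this trusts a constant rate where no run looked, since the lowest amount shown is Wednesday's 26%, so you stop there and credit target nothing below it. Grey then gets 36.7%. Blue's level is 665%, above the whole charge, and on this estimate blue comes down to the same 26% of starting material at 7.41 h with 67.7% of target. By the same estimate violet makes 22.8% of target by 2.5 h, keeps 74.2% of starting material, and reaches 49.1% of target. You commit to blue.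

**The forecast.** It differs, naming violet with 67% for violet, 66% for blue and 55% for grey: “Violet and blue are nearly tied; violet is a slight pick.”

**The result.** Blue ends best with 67.3%, against 42.3% for violet and 29.4% for grey, and grey holds 47.5% of uncatalysed product at 8.00 h, more than its target.

    starting material + protic impurity → quenched substrate (k = 2.58 × 10⁻⁴ M⁻¹ s⁻¹, Ea = 74.0 kJ mol⁻¹)
    starting material + free enzyme → target + free enzyme, rate k2*[starting material]^2.5*[free enzyme]/(1 + ([starting material]/Kh2)^2.5) (21.0 mM, k = 7540 M⁻²·⁵ s⁻¹, Ea = 9.00 kJ mol⁻¹)
    free enzyme → unfolded enzyme (k = 3.14 × 10⁻⁶ s⁻¹, Ea = 251 kJ mol⁻¹)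
    starting material → uncatalysed product (k = 7.65 × 10⁻⁵ s⁻¹, Ea = 102 kJ mol⁻¹)
    starting material + target → side product (k = 7.70 × 10⁻⁴ M⁻¹ s⁻¹, Ea = 51.0 kJ mol⁻¹)
    (constants at 20 °C)

**Less enzyme.** Take the neighbour of violet charged with 2.8 × 10⁻⁶ M of free enzyme: scaling the hot level by the enzyme gives 23.5%, under Wednesday's 26%, and that flask ends with 48.9% of uncatalysed product against 21.2% of target.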